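Target **13** is the achiral 4-pyranone O1–C2(OMe)–C3(Me)–C4(=O)–C5(Me)–C6(chain). Ring atoms C2 to C5, with their OMe, Me, carbonyl and Me, are taken from one electron-rich diene; C6, O1 and the 11-acetoxyundecyl chain are taken from one aldehyde.
Last disconnection: the C5=C6 double bond, made by dehydrogenating 2,3-dihydro-4-pyranone **11** through its silyl dienol ether **12**.
Key disconnection: C5–C6 and O1–C2 of **11**, formed together by a Lewis-acid hetero-Diels–Alder reaction of silyloxy ketene-acetal diene **6** with aldehyde **9**; this closes the only ring.
Diene **6** comes from acyl ketene acetal **5** by enol silylation, **5** from 1,1-dimethoxypropene **3** and propionyl chloride **4**, and **3** from trimethyl orthopropionate **1**.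
Aldehyde **9** comes from 1,12-dodecanediol **7** by monoacetylation and oxidation.

Key step: step 7

Remark: the target has no stereogenic element, so no step has to control configuration; the ring numbering above is also used for the dihydro precursors.

Step 1
Reactants: 1 trimethyl orthopropionate (1,1,1-trimethoxypropane)
Product: 2 2-bromo-1,1,1-trimethoxypropane (racemic)
Conditions: Br2 (1.0 equiv), pyridine, 0–10 °C
Reagents that add atoms: bromine, BrBr
Why: α-Bromination of an ortho ester in pyridine proceeds through the small equilibrium amount of ketene acetal, and pyridine takes up the HBr so the acid-labile ortho ester survives; the new centre is racemic and is removed in step 2.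

Step 2
Reactants: 2 2-bromo-1,1,1-trimethoxypropane
Product: 3 1,1-dimethoxyprop-1-ene (methylketene dimethyl acetal)
Conditions: Na dispersion (2.1 equiv), mesitylene, 105 °C; fractional distillation under N2
Reagents that add atoms: none
Why: Boord-type reductive β-elimination, in which sodium reduces the C–Br bond and the carbanion expels methoxide, is the classical access to alkylketene acetals and keeps the medium basic, as the acid-sensitive product requires.

Step 3
Reactants: 3 1,1-dimethoxyprop-1-ene; 4 propionyl chloride
Product: 5 1,1-dimethoxy-2-methylpent-1-en-3-one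
Conditions: 2,6-lutidine (1.2 equiv), Et2O, −20 °C → rt; filter, distil at reduced pressure
Reagents that add atoms: none
Why: C-Acylation of the ketene acetal at its nucleophilic β-carbon by the acid chloride (the ketene-acetal counterpart of the Stork enamine acylation) gives an acyl dimethoxycarbenium ion whose very acidic proton the hindered base removes, and the base is too weak to turn the acid chloride into a ketene.

Step 4
Reactants: 5 1,1-dimethoxy-2-methylpent-1-en-3-one
Product: 6 (Z)-[(1,1-dimethoxy-2-methylpenta-1,3-dien-3-yl)oxy]trimethylsilane
Conditions: LDA (commercial solution, 1.05 equiv), THF, −78 °C; TMSCl, −78 °C → rt; pentane, filter, bulb-to-bulb distillation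
Reagents that add atoms: chlorotrimethylsilane, C[Si](C)(C)Cl
Why: Kinetic deprotonation at the ethyl CH2, the only enolisable position, and O-silylation (silyl enol ether formation) give the 2-silyloxy diene; the Z enol ether (methyl cis to OSiMe3) is expected for a branched alkenyl ethyl ketone, and either geometry would serve because the sp3 centres of the key step are erased later.

Step 5
Reactants: 7 1,12-dodecanediol (3 equiv)
Product: 8 12-hydroxydodecyl acetate
Conditions: Ac2O (1.0 equiv), pyridine, DMAP (cat.), THF, 0 °C → rt; chromatography, diol recovered
Reagents that add atoms: acetic anhydride, CC(=O)OC(C)=O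
Why: DMAP-catalysed acylation with one equivalent of anhydride against excess symmetrical diol should give mainly the monoacetate, which is separated from recovered diol and diacetate.

Step 6
Reactants: 8 12-hydroxydodecyl acetate
Product: 9 12-oxododecyl acetate
Conditions: TEMPO (10 mol %), PhI(OAc)2 (1.1 equiv), CH2Cl2, rt
Reagents that add atoms: none
Why: The TEMPO/PhI(OAc)2 oxoammonium oxidation takes a primary alcohol to the aldehyde without over-oxidation and leaves the acetate untouched.

Step 7
Reactants: 6 (Z)-[(1,1-dimethoxy-2-methylpenta-1,3-dien-3-yl)oxy]trimethylsilane (1.3 equiv); 9 12-oxododecyl acetate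
Product: 11 11-(6-methoxy-3,5-dimethyl-4-oxo-3,4-dihydro-2H-pyran-2-yl)undecyl acetate (mixture of racemic cis and trans isomers), via cyclic ortho ester cycloadduct 10 (not isolated)
Conditions: Eu(fod)3 (5 mol %), CH2Cl2, rt, strictly anhydrous; then TFA (0.1 equiv), 0 °C; Et3N quench, chromatography on Et3N-deactivated silica
Reagents that add atoms: none
Why: The europium Lewis acid activates the aldehyde, and the diene, raised in energy by three oxygen donors, attacks the carbonyl carbon with its silyl-enol-ether terminus to form C5–C6 while the aldehyde oxygen bonds to the dimethoxy carbon to form O1–C2; this is the Lewis-acid hetero-Diels–Alder reaction of alkoxy silyloxy dienes with aldehydes, which may equally run as a vinylogous Mukaiyama aldol followed by cyclisation. The six-membered ring closes as a [4+2] cycloaddition, equivalent in the stepwise sense to 6-endo attack of the aldolate oxygen on the dialkoxy-stabilised carbon, and gives ortho ester 10. Catalytic TFA ionises the ortho ester, and loss of methoxide and the silyl group as MeOSiMe3 unveils the vinylogous carbonate 11; water must be excluded because it would turn 10 into a lactone. The two new sp3 centres at C5 and C6 are not controlled and need not be, since both are removed in step 8. The selectivity that counts is regiochemical, bond formation at the diene terminus and not at the central ketene-acetal carbon, and the polarisation of the diene secures it: attack at the unhindered terminus gives a cation stabilised by all three oxygens, whereas attack at the central carbon would build a quaternary centre and a less stabilised ion. The unhindered aliphatic aldehyde is far more electrophilic than the acetate, which is not touched.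

Step 8
Reactants: 11 11-(6-methoxy-3,5-dimethyl-4-oxo-3,4-dihydro-2H-pyran-2-yl)undecyl acetate
Product: 13 11-(6-methoxy-3,5-dimethyl-4-oxo-4H-pyran-2-yl)undecyl acetate, via silyl dienol ether 12 (not isolated)
Conditions: TMSOTf (1.15 equiv), i-Pr2NEt (1.2 equiv), CH2Cl2, −78 → −20 °C; then DDQ (1.3 equiv, in THF), −78 → 0 °C; aq. NaHCO3
Reagents that add atoms: none
Why: Soft enolisation (O-silylation of the vinylogous-carbonate carbonyl, then deprotonation at C5, the only α-CH) spares the acetate that a lithium amide would also deprotonate, and DDQ then takes hydride from C6–H of the 2H-pyran (DDQ dehydrogenation of a silyl enol ether) to give an aromatic 4-silyloxypyrylium ion that loses the silyl group to the pyranone; working cold keeps the 2H-pyran from electrocyclic ring opening, and both sp3 ring centres disappear.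

Compound list
1 | trimethyl orthopropionate (1,1,1-trimethoxypropane) | CCC(OC)(OC)OC | starting material
2 | 2-bromo-1,1,1-trimethoxypropane (racemic) | CC(Br)C(OC)(OC)OC | intermediate
3 | 1,1-dimethoxyprop-1-ene | CC=C(OC)OC | intermediate
4 | propionyl chloride | CCC(Cl)=O | starting material
5 | 1,1-dimethoxy-2-methylpent-1-en-3-one | CCC(=O)C(C)=C(OC)OC | intermediate
6 | (Z)-[(1,1-dimethoxy-2-methylpenta-1,3-dien-3-yl)oxy]trimethylsilane | C/C=C(\O[Si](C)(C)C)C(C)=C(OC)OC | intermediate
7 | 1,12-dodecanediol | OCCCCCCCCCCCCO | starting material
8 | 12-hydroxydodecyl acetate | CC(=O)OCCCCCCCCCCCCO | intermediate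
9 | 12-oxododecyl acetate | CC(=O)OCCCCCCCCCCCC=O | intermediate
10 | 11-[6,6-dimethoxy-3,5-dimethyl-4-(trimethylsilyloxy)-3,6-dihydro-2H-pyran-2-yl]undecyl acetate (diastereomer mixture, not isolated) | COC1(OC)OC(CCCCCCCCCCCOC(C)=O)C(C)C(O[Si](C)(C)C)=C1C | intermediate
11 | 11-(6-methoxy-3,5-dimethyl-4-oxo-3,4-dihydro-2H-pyran-2-yl)undecyl acetate (racemic cis/trans mixture) | COC1=C(C)C(=O)C(C)C(CCCCCCCCCCCOC(C)=O)O1 | intermediate
12 | 11-[6-methoxy-3,5-dimethyl-4-(trimethylsilyloxy)-2H-pyran-2-yl]undecyl acetate (racemic, not isolated) | COC1=C(C)C(O[Si](C)(C)C)=C(C)C(CCCCCCCCCCCOC(C)=O)O1 | intermediate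
13 | 11-(6-methoxy-3,5-dimethyl-4-oxo-4H-pyran-2-yl)undecyl acetate (achiral) | COc1oc(CCCCCCCCCCCOC(C)=O)c(C)c(=O)c1C | target

Total steps: 8. Longest linear sequence: 6 (steps 1, 2, 3, 4, 7, 8).

Steps most likely to fail

Step 7. The Lewis acid may consume the diene by protodesilylation or demethylation of the ketene acetal before it adds, bond formation may occur at the central carbon, or traces of water may turn the ortho ester into a lactone instead of letting it lose methanol. The fallback sets out from 9 and returns at 13, replacing steps 7 and 8. The dianion of commercial methyl 2-methyl-3-oxopentanoate (NaH, then n-BuLi, THF, −78 °C) adds through its terminal carbanion to 9 to give methyl 16-acetoxy-5-hydroxy-2,4-dimethyl-3-oxohexadecanoate F1. Dess–Martin periodinane oxidises this to methyl 16-acetoxy-2,4-dimethyl-3,5-dioxohexadecanoate F2, and DBU in warm toluene closes it to 11-(4-hydroxy-3,5-dimethyl-6-oxo-6H-pyran-2-yl)undecyl acetate F3. Methylation of F3 at the ring carbonyl oxygen with methyl triflate (or dimethyl sulfate over CaCO3) should then give 13, with separation from any 4-methoxy-2-pyranone isomer.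

Step 8. The 2H-pyran silyl dienol ether may open electrocyclically to an acyclic dienoate, the O-silylated cation may be demethylated by the amine, or DDQ may add at C5 instead of abstracting hydride. The fallback sets out from 9 and 6 and returns at 13, forming the ring directly at the pyranone oxidation level so that no dehydrogenation is needed. Pinnick oxidation of 9 (NaClO2, NaH2PO4, 2-methyl-2-butene) gives 12-acetoxydodecanoic acid F4, and oxalyl chloride with catalytic DMF gives 12-chloro-12-oxododecyl acetate F5. Diene 6 is C-acylated at its terminus by F5 (CH2Cl2, −78 °C → rt) to give 16,16-dimethoxy-13,15-dimethyl-12,14-dioxohexadec-15-en-1-yl acetate F6. Under PPTS the enol oxygen of F6 closes onto the dimethoxy carbon with loss of methanol to give 13.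

Step 3. Chloride may demethylate the acylated dimethoxycarbenium ion before it is deprotonated, diverting material to the β-keto ester, or the volatile, moisture-sensitive ketene acetal may be lost. The fallback sets out from 4 and returns at 5 without any free ketene acetal. Friedel–Crafts acylation of commercial 1,1-dichloropropene with 4 and AlCl3 in CH2Cl2 gives 1,1,1-trichloro-2-methylpentan-3-one F7, and Et3N dehydrochlorinates it to 1,1-dichloro-2-methylpent-1-en-3-one F8. Two addition–eliminations with NaOMe (2 equiv, MeOH, 0 °C) then give 5.

Further compounds
F1 | step 7 | methyl 16-acetoxy-5-hydroxy-2,4-dimethyl-3-oxohexadecanoate (diastereomer mixture) | COC(=O)C(C)C(=O)C(C)C(O)CCCCCCCCCCCOC(C)=O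
F2 | step 7 | methyl 16-acetoxy-2,4-dimethyl-3,5-dioxohexadecanoate | COC(=O)C(C)C(=O)C(C)C(=O)CCCCCCCCCCCOC(C)=O
F3 | step 7 | 11-(4-hydroxy-3,5-dimethyl-6-oxo-6H-pyran-2-yl)undecyl acetate | CC(=O)OCCCCCCCCCCCc1oc(=O)c(C)c(O)c1C
F4 | step 8 | 12-acetoxydodecanoic acid | CC(=O)OCCCCCCCCCCCC(=O)O
F5 | step 8 | 12-chloro-12-oxododecyl acetate | CC(=O)OCCCCCCCCCCCC(Cl)=O
F6 | step 8 | 16,16-dimethoxy-13,15-dimethyl-12,14-dioxohexadec-15-en-1-yl acetate | COC(OC)=C(C)C(=O)C(C)C(=O)CCCCCCCCCCCOC(C)=O
F7 | step 3 | 1,1,1-trichloro-2-methylpentan-3-one | CCC(=O)C(C)C(Cl)(Cl)Cl
F8 | step 3 | 1,1-dichloro-2-methylpent-1-en-3-one | CCC(=O)C(C)=C(Cl)Cl
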